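**Retrosynthetic overview**
- Target ⇐ LiBH(s-Bu)3 reduction of the 3,3′-diketone ⇐ oxidation of the 3β,3′β-diol ⇐ removal of one ring sulfone.
- Key step: one Cp2TiCl-mediated radical double bicyclisation of an acyclic C30 bis-epoxide forms C4–C5 and C9–C10 (ring A, then ring B) and C4′–C5′ and C9′–C10′ (ring A′, then ring B′) together.
- The chain itself tells the two ends apart: an allylic sulfone at C7 is expelled as PhSO2• (gives C7=C8), while ring B′ closes 6-exo beside a pre-set C8′ methyl centre (gives the saturated half).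
- Bis-epoxide ⇐ two-directional alkylation of a C10 bis-sulfone with two (S)-6,7-epoxygeranyl bromides.
- C10 bis-sulfone ⇐ isoprene–PhSO2Cl adduct + alkenylzirconium from (S)-3-bromo-2-methylpropan-1-ol; arm ⇐ 5-bromo-2-methylpent-2-ene + methyl but-2-ynoate.

Assumption: each decalin is numbered as a drimane (C1–C12; primes for the saturated half; C11–C11′ is the central bond), and the sulfonyl-bearing carbons are carried as epimer mixtures because both sulfones are later lost.

**Route**

Step 1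
Reactants: 1 isoprene (2-methylbuta-1,3-diene)
Product: 2 {[(2E)-4-chloro-2-methylbut-2-en-1-yl]sulfonyl}benzene
Conditions: PhSO2Cl, CuCl (2 mol%), Et3N·HCl (2 mol%), MeCN, 100 °C (sealed tube); recrystallisation
Reagents that add atoms: benzenesulfonyl chloride, O=S(=O)(Cl)c1ccccc1
Why: Copper-catalysed atom-transfer radical addition (Kharasch type) in which PhSO2• adds to the methyl-substituted diene terminus and chlorine is transferred to the primary end of the allyl radical, giving the (E)-1,4-adduct with no stereocentre.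

Step 2
Reactants: 3 (2S)-3-bromo-2-methylpropan-1-ol
Product: 4 (2S)-2-methyl-3-(phenylsulfonyl)propan-1-ol
Conditions: PhSO2Na, DMF, 80 °C
Reagents that add atoms: sodium benzenesulfinate, [Na+].[O-]S(=O)c1ccccc1
Why: SN2 S-alkylation of the sulfinate at the primary bromide, which leaves the methyl-bearing stereocentre untouched.

Step 3
Reactants: 4 (2S)-2-methyl-3-(phenylsulfonyl)propan-1-ol
Product: 5 (2S)-2-methyl-3-(phenylsulfonyl)propanal
Conditions: DMP, CH2Cl2, 0 °C → rt; used at once
Reagents that add atoms: none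
Why: Dess–Martin oxidation under neutral conditions avoids base-induced loss of sulfinate and epimerisation of the α-stereocentre.

Step 4
Reactants: 5 (2S)-2-methyl-3-(phenylsulfonyl)propanal
Product: 6 {[(2S)-2-methylbut-3-yn-1-yl]sulfonyl}benzene
Conditions: TMSCHN2, LiN(i-Pr)2, THF, −78 °C; add 5, −78 → 0 °C; H2O
Reagents that add atoms: (trimethylsilyl)diazomethane, C[Si](C)(C)C=[N+]=[N-]
Why: Colvin homologation, in which carbonyl addition of lithiated TMS-diazomethane at −78 °C, Peterson elimination and 1,2-H shift of the alkylidene carbene outrun enolisation, so the stereocentre is kept.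

Step 5
Reactants: 6 {[(2S)-2-methylbut-3-yn-1-yl]sulfonyl}benzene; 2 {[(2E)-4-chloro-2-methylbut-2-en-1-yl]sulfonyl}benzene
Product: 8 (2E,5E,7S)-2,7-dimethyl-1,8-bis(phenylsulfonyl)octa-2,5-diene, via alkenylzirconocene chloride 7 (not isolated)
Conditions: Cp2Zr(H)Cl, THF, rt; then 2, Pd(PPh3)4 (5 mol%), THF, rt
Reagents that add atoms: none
Why: syn-Hydrozirconation gives the (E)-alkenylzirconium, and Negishi-type palladium-catalysed allylation joins it to the CH2 terminus of the π-allyl from 2 under base-free conditions with retention of both alkene geometries.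

Step 6
Reactants: 9 5-bromo-2-methylpent-2-ene; 10 methyl but-2-ynoate
Product: 13 methyl (2E)-3,7-dimethylocta-2,6-dienoate, via 4-methylpent-3-enylmagnesium bromide 11 (not isolated), via 4-methylpent-3-enylcopper 12 (not isolated)
Conditions: Mg, THF; CuBr·SMe2, THF, −40 °C; 10, −78 °C; aq. NH4Cl at −78 °C
Reagents that add atoms: none
Why: syn-Carbocupration of the ynoate at −78 °C with cold protonation of the alkenylcopper gives the (2E)-enoate (Corey–Katzenellenbogen stereocontrol).

Step 7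
Reactants: 13 methyl (2E)-3,7-dimethylocta-2,6-dienoate
Product: 14 methyl (2E,6S)-6,7-epoxy-3,7-dimethyloct-2-enoate
Conditions: L-fructose-derived Shi ketone (30 mol%), KHSO5, K2CO3 (pH 10.5), Bu4NHSO4 (cat.), MeCN–CH2(OMe)2–H2O, 0 °C
Reagents that add atoms: potassium peroxymonosulfate, [K+].[O-]S(=O)(=O)OO
Why: Shi asymmetric epoxidation, in which the chiral dioxirane reacts only at the electron-rich 6,7-alkene (the enoate alkene is deactivated) through a spiro transition state that gives the (6S)-epoxide.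

Step 8
Reactants: 14 methyl (2E,6S)-6,7-epoxy-3,7-dimethyloct-2-enoate
Product: 15 (2E,6S)-6,7-epoxy-3,7-dimethyloct-2-en-1-ol
Conditions: i-Bu2AlH (2.2 equiv), CH2Cl2, −78 °C; aq. potassium sodium tartrate
Reagents that add atoms: none
Why: 1,2-Reduction of the conjugated ester by i-Bu2AlH at −78 °C gives the allylic alcohol without opening the trisubstituted epoxide.

Step 9
Reactants: 15 (2E,6S)-6,7-epoxy-3,7-dimethyloct-2-en-1-ol
Product: 16 (2E,6S)-1-bromo-6,7-epoxy-3,7-dimethyloct-2-ene
Conditions: CBr4, PPh3, CH2Cl2, 0 °C; used directly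
Reagents that add atoms: carbon tetrabromide, BrC(Br)(Br)Br
Why: Appel bromination (SN2 on the alkoxyphosphonium salt) under neutral conditions keeps the epoxide and the E-alkene intact.

Step 10
Reactants: 8 (2E,5E,7S)-2,7-dimethyl-1,8-bis(phenylsulfonyl)octa-2,5-diene; 16 (2E,6S)-1-bromo-6,7-epoxy-3,7-dimethyloct-2-ene (2.3 equiv)
Product: 18 (3S,6E,10E,13E,15S,18E,22S)-2,3:22,23-diepoxy-2,6,10,15,19,23-hexamethyl-9,16-bis(phenylsulfonyl)tetracosa-6,10,13,18-tetraene, via dilithio bis-sulfone 17 (not isolated)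
Conditions: n-BuLi (2.2 equiv), THF–DMPU, −78 °C; then 16, −78 → −40 °C
Reagents that add atoms: none
Why: Two-directional Biellmann-type alkylation, in which both α-sulfonyl carbanions react by SN2 at the allylic bromide (α-attack for the allyl sulfone) far faster than at the hindered epoxide, and the two new sulfonyl-bearing centres need no control.

Step 11
Reactants: 18 (3S,6E,10E,13E,15S,18E,22S)-2,3:22,23-diepoxy-2,6,10,15,19,23-hexamethyl-9,16-bis(phenylsulfonyl)tetracosa-6,10,13,18-tetraene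
Product: 19 (3β)-11-[(3′β,8′βH)-3′-hydroxy-7′-(phenylsulfonyl)driman-11′-yl]drim-7-en-3-ol
Conditions: Cp2TiCl2 (6 equiv), Mn (12 equiv), THF, rt; the green Cp2TiCl solution added over 6 h to 18 (3 mM in THF), rt; then 1 M HCl
Reagents that add atoms: none
Why: Proposed new method: Cp2TiCl opens each (S)-epoxide homolytically to the tertiary β-titanoxy radical, whose chair–chair 6-endo/6-endo cascade on the left ends by β-scission of PhSO2• from C7 (as in radical allylations with allyl sulfones), fixing the alkene at C7=C8, while on the right 6-endo closure is followed by 6-exo attack at C9′ of the disubstituted alkene with the pre-set C8′ methyl and C11′ equatorial, the secondary C11′ radical being trapped by Cp2TiCl and protonated; the epoxide centres set the absolute sense (equatorial O–Ti, trans ring fusions, C9–H and C9′–H anti to the angular methyls), and the closest known chemistry is the Cp2TiCl-mediated radical cyclisation of epoxypolyprenes.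

Step 12
Reactants: 19 (3β)-11-[(3′β,8′βH)-3′-hydroxy-7′-(phenylsulfonyl)driman-11′-yl]drim-7-en-3-ol
Product: 20 (3β)-11-[(3′β,8′βH)-3′-hydroxydriman-11′-yl]drim-7-en-3-ol
Conditions: 6% Na(Hg), MeOH–THF, −20 °C → rt
Reagents that add atoms: none
Why: Reductive desulfonylation by electron transfer (C–S cleavage, then protonation of the carbanion) removes the ring sulfone and its uncontrolled centre without touching the trisubstituted alkene.

Step 13
Reactants: 20 (3β)-11-[(3′β,8′βH)-3′-hydroxydriman-11′-yl]drim-7-en-3-ol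
Product: 21 11-[(8′βH)-3′-oxodriman-11′-yl]drim-7-en-3-one
Conditions: DMP (3 equiv), CH2Cl2, rt
Reagents that add atoms: none
Why: Dess–Martin oxidation of both secondary alcohols, with no epimerisable centre next to either ketone on the ring-fusion side because C4 and C4′ are quaternary.

Step 14
Reactants: 21 11-[(8′βH)-3′-oxodriman-11′-yl]drim-7-en-3-one
Product: 22 (3α)-11-[(3′α,8′βH)-3′-hydroxydriman-11′-yl]drim-7-en-3-ol
Conditions: LiBH(s-Bu)3 (3 equiv), THF, −78 °C; then H2O
Reagents that add atoms: none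
Why: Steric approach control, in which the bulky hydride attacks each 4,4-dimethyl-3-ketone along the equatorial trajectory and gives the axial alcohols, as in known 3-oxo-triterpenoid to 3-epi-alcohol reductions.

**Compound list**
1 | isoprene (2-methylbuta-1,3-diene) | C=CC(C)=C | starting material
2 | {[(2E)-4-chloro-2-methylbut-2-en-1-yl]sulfonyl}benzene | ClC/C=C(\C)CS(=O)(=O)c1ccccc1 | intermediate
3 | (2S)-3-bromo-2-methylpropan-1-ol | OC[C@H](C)CBr | starting material
4 | (2S)-2-methyl-3-(phenylsulfonyl)propan-1-ol | OC[C@H](C)CS(=O)(=O)c1ccccc1 | intermediate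
5 | (2S)-2-methyl-3-(phenylsulfonyl)propanal | O=C[C@H](C)CS(=O)(=O)c1ccccc1 | intermediate
6 | {[(2S)-2-methylbut-3-yn-1-yl]sulfonyl}benzene | C#C[C@H](C)CS(=O)(=O)c1ccccc1 | intermediate
7 | chlorobis(cyclopentadienyl)[(1E,3S)-3-methyl-4-(phenylsulfonyl)but-1-en-1-yl]zirconium | Cl[Zr](/C=C/[C@H](C)CS(=O)(=O)c1ccccc1)(C1C=CC=C1)C1C=CC=C1 | intermediate
8 | (2E,5E,7S)-2,7-dimethyl-1,8-bis(phenylsulfonyl)octa-2,5-diene | O=S(=O)(c1ccccc1)C/C(C)=C/C/C=C/[C@H](C)CS(=O)(=O)c1ccccc1 | intermediate
9 | 5-bromo-2-methylpent-2-ene | CC(C)=CCCBr | starting material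
10 | methyl but-2-ynoate | CC#CC(=O)OC | starting material
11 | 4-methylpent-3-enylmagnesium bromide | CC(C)=CCC[Mg]Br | intermediate
12 | 4-methylpent-3-enylcopper | CC(C)=CCC[Cu] | intermediate
13 | methyl (2E)-3,7-dimethylocta-2,6-dienoate (methyl geranate) | CC(C)=CCC/C(C)=C/C(=O)OC | intermediate
14 | methyl (2E,6S)-6,7-epoxy-3,7-dimethyloct-2-enoate | CC1(C)O[C@H]1CC/C(C)=C/C(=O)OC | intermediate
15 | (2E,6S)-6,7-epoxy-3,7-dimethyloct-2-en-1-ol | CC1(C)O[C@H]1CC/C(C)=C/CO | intermediate
16 | (2E,6S)-1-bromo-6,7-epoxy-3,7-dimethyloct-2-ene | CC1(C)O[C@H]1CC/C(C)=C/CBr | intermediate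
17 | 1,8-dilithio derivative of 8 (lithium on both sulfonyl-bearing carbons) | [Li]C(S(=O)(=O)c1ccccc1)/C(C)=C/C/C=C/[C@H](C)C([Li])S(=O)(=O)c1ccccc1 | intermediate
18 | (3S,6E,10E,13E,15S,18E,22S)-2,3:22,23-diepoxy-2,6,10,15,19,23-hexamethyl-9,16-bis(phenylsulfonyl)tetracosa-6,10,13,18-tetraene (epimer mixture at C9 and C16) | CC1(C)O[C@H]1CC/C(C)=C/CC(S(=O)(=O)c1ccccc1)/C(C)=C/C/C=C/[C@H](C)C(S(=O)(=O)c1ccccc1)C/C=C(\C)CC[C@@H]1OC1(C)C | intermediate
19 | (3β)-11-[(3′β,8′βH)-3′-hydroxy-7′-(phenylsulfonyl)driman-11′-yl]drim-7-en-3-ol (both halves 5α-H, 9α-H, 10β-Me; both hydroxyls equatorial; 8′-methyl equatorial; 7′-epimer mixture) | CC1=CC[C@H]2C(C)(C)[C@@H](O)CC[C@]2(C)[C@H]1CC[C@H]1[C@H](C)C(S(=O)(=O)c3ccccc3)C[C@H]2C(C)(C)[C@@H](O)CC[C@]12C | intermediate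
20 | (3β)-11-[(3′β,8′βH)-3′-hydroxydriman-11′-yl]drim-7-en-3-ol (onocer-7-ene-3β,21α-diol) | CC1=CC[C@H]2C(C)(C)[C@@H](O)CC[C@]2(C)[C@H]1CC[C@H]1[C@H](C)CC[C@H]2C(C)(C)[C@@H](O)CC[C@]12C | intermediate
21 | 11-[(8′βH)-3′-oxodriman-11′-yl]drim-7-en-3-one (onocer-7-ene-3,21-dione) | CC1=CC[C@H]2C(C)(C)C(=O)CC[C@]2(C)[C@H]1CC[C@H]1[C@H](C)CC[C@H]2C(C)(C)C(=O)CC[C@]12C | intermediate
22 | (3α)-11-[(3′α,8′βH)-3′-hydroxydriman-11′-yl]drim-7-en-3-ol (onocer-7-ene-3α,21β-diol; both hydroxyls axial) | CC1=CC[C@H]2C(C)(C)[C@H](O)CC[C@]2(C)[C@H]1CC[C@H]1[C@H](C)CC[C@H]2C(C)(C)[C@H](O)CC[C@]12C | target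

**Totals**
Total step count: 14. Longest linear sequence: 9 steps (steps 6–14, or steps 2–5 followed by 10–14).

**Steps most likely to fail, with fallbacks**

Step 11 (double radical bicyclisation). The 6-exo closure of ring B′ onto an unactivated alkene is slow and may lose to premature termination of the C10′ radical or to 7-endo closure, and the two cascades must not disturb each other. Fallback, from 8 back to 19, running the two cascades separately: n-BuLi (1.05 equiv, THF, −78 °C) removes only the more acidic allylic α-sulfonyl proton of 8, and alkylation with 16 (1.0 equiv) gives (3S)-2,2-dimethyl-3-[(3E,7E,10E,12S)-3,7,12-trimethyl-6,13-bis(phenylsulfonyl)trideca-3,7,10-trien-1-yl]oxirane F3. Cp2TiCl (slow addition, THF) then closes rings A and B alone with loss of PhSO2• to give (3β)-11-[(1E,3S)-3-methyl-4-(phenylsulfonyl)but-1-en-1-yl]drim-7-en-3-ol F4. n-BuLi (2.2 equiv, forming the alkoxide and the α-sulfonyl carbanion) and 16 give (3β)-11-[(1E,3S,6E)-9-[(2S)-3,3-dimethyloxiran-2-yl]-3,7-dimethyl-4-(phenylsulfonyl)nona-1,6-dien-1-yl]drim-7-en-3-ol F5. A second cyclisation tuned only for the 6-endo/6-exo cascade (Cp2TiCl2 20 mol%, Mn, 2,4,6-collidine hydrochloride, THF, high dilution) closes rings A′ and B′ and returns to 19.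

Step 4 (alkyne from the β-sulfonyl aldehyde). The base may enolise 5, causing E1cB loss of sulfinate or epimerisation. Fallback, from 5 back to 6, with a neutral olefination first: CBr4 and PPh3 (CH2Cl2, 0 °C) give {[(2S)-4,4-dibromo-2-methylbut-3-en-1-yl]sulfonyl}benzene F1, and n-BuLi (3.2 equiv, THF, −78 °C, cold quench) converts F1 by bromine–lithium exchange and Fritsch–Buttenberg–Wiechell rearrangement into 6.

Step 5 (alkenylzirconium–allyl chloride coupling). Slow transmetalation could allow π-allyl isomerisation (loss of the 2E geometry) or elimination of 2 to the sulfonyl diene. Fallback, from 6 back to 8, through an isolated alkenyl metal and a different coupling: Bu3SnH with PdCl2(PPh3)2 (THF, rt) gives tributyl[(1E,3S)-3-methyl-4-(phenylsulfonyl)but-1-en-1-yl]stannane F2, which is purified and joined to 2 by a base-free Stille allylation (Pd2(dba)3, P(2-furyl)3, NMP, 40 °C) to return to 8.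

**Further compounds**
F1 | step 4 | {[(2S)-4,4-dibromo-2-methylbut-3-en-1-yl]sulfonyl}benzene | BrC(Br)=C[C@H](C)CS(=O)(=O)c1ccccc1
F2 | step 5 | tributyl[(1E,3S)-3-methyl-4-(phenylsulfonyl)but-1-en-1-yl]stannane | CCCC[Sn](CCCC)(CCCC)/C=C/[C@H](C)CS(=O)(=O)c1ccccc1
F3 | step 11 | (3S)-2,2-dimethyl-3-[(3E,7E,10E,12S)-3,7,12-trimethyl-6,13-bis(phenylsulfonyl)trideca-3,7,10-trien-1-yl]oxirane | CC1(C)O[C@H]1CC/C(C)=C/CC(S(=O)(=O)c1ccccc1)/C(C)=C/C/C=C/[C@H](C)CS(=O)(=O)c1ccccc1
F4 | step 11 | (3β)-11-[(1E,3S)-3-methyl-4-(phenylsulfonyl)but-1-en-1-yl]drim-7-en-3-ol | CC1=CC[C@H]2C(C)(C)[C@@H](O)CC[C@]2(C)[C@H]1C/C=C/[C@H](C)CS(=O)(=O)c1ccccc1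
F5 | step 11 | (3β)-11-[(1E,3S,6E)-9-[(2S)-3,3-dimethyloxiran-2-yl]-3,7-dimethyl-4-(phenylsulfonyl)nona-1,6-dien-1-yl]drim-7-en-3-ol | CC1=CC[C@H]2C(C)(C)[C@@H](O)CC[C@]2(C)[C@H]1C/C=C/[C@H](C)C(S(=O)(=O)c1ccccc1)C/C=C(\C)CC[C@@H]1OC1(C)C
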